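Its constants come from no measurement; what happens was integrated by code.

6 questions stand on 3 flasks: which substrate-bearing species leads at the end, and how large its share is.

| flask | substrate | gas | capture agent | free catalyst | added ligand | time |
|---|---|---|---|---|---|---|
| west | 20 mM | 6.3 mM (held) | 2.00 mM | 0.3 mol% | 93 µM | 2.0 h |
| south | 20 mM | 6.3 mM (held) | 2.00 mM | 0.75 mol% | 93 µM | 2.0 h |
| north | 20 mM | 6.3 mM (held) | 2.00 mM | 1.9 mol% | 93 µM | 2.0 h |

    substrate + catalyst intermediate B ⇌ catalyst intermediate C (K1 = 17 M⁻¹, k1 = 19800 M⁻¹ h⁻¹)
    catalyst intermediate A → catalyst intermediate B (k2 = 62.0 h⁻¹)
    gas ⇌ reagent, rate k3*(csat - [reagent]) (k3 = 0.717 h⁻¹, csat = 6.3 mM)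
    catalyst intermediate C → free catalyst + target (k4 = 376 h⁻¹)
    reagent + free catalyst → catalyst intermediate A (k5 = 2.12 × 10⁵ M⁻¹ h⁻¹)
    catalyst intermediate C + capture agent → trapped intermediate (k6 = 3000 M⁻¹ h⁻¹)
    free catalyst + added ligand ⇌ idle complex, settled at all times (K7 = 29000 M⁻¹)

- which of these there is most of at the end, counted by the substrate in it, west (catalyst intermediate C / substrate / trapped intermediate / target)
- which of these there is most of at the end, counted by the substrate in it, south (catalyst intermediate C / substrate / trapped intermediate / target)
- which of these there is most of at the end, counted by the substrate in it, north (catalyst intermediate C / substrate / trapped intermediate / target)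
- final amount of the leader among these, as a percentage of the substrate charged, in west
- final amount of the leader among these, as a percentage of the substrate charged, in south
- final amount of the leader among these, as a percentage of the substrate charged, in north

- at the start none of reagent is dissolved
- run time (west): 2.0 h

1. Take the fast ligand balance as holding at all times. Its constant times added ligand at the start of west is 2.7, and the idle complex can return free catalyst, so this balance is left out of the count below.

2. Catalyst intermediate C has two exits: release of target at 376 h⁻¹, and capture at 6.00 h⁻¹ with the capture agent as charged. Their ratio, 62.7, is the turnover number: target made per catalyst trapped.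

3. Multiplying that ratio by the loading gives the reach, the target the catalyst can make before it is trapped, with the capture agent as charged and counted in units of the substrate charge: 0.188 in west, 0.470 in south and 1.19 in north.

4. The reach has no clock, so one number is not enough. Gas supplies at most 0.452 of the substrate charge as reagent in 2.0 h, and each target made costs one reagent. In north this lies below the reach, and in south too, while in west the reach is less than the gas supply.

5. This reckoning stops at estimated floors for substrate: about 81.2% in west, and 54.8% in south and north. Substrate therefore stays ahead of target in west, south and north.

6. The forecast names substrate, substrate and substrate for west, south and north, at 89.3%, 75% and 58.5%: “Treat this as a catalytic cycle fed by gas transfer, with catalyst death by capture of C.” It commits to values where this reckoning gives estimated floors, and each value lies above its floor.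

7. The simulation gives substrate leading in west at 89.5%, substrate in south at 75.7% and substrate in north at 58.7%, so the forecast holds within its margins.

8. Target divided by reach estimates the trapped share of the catalyst: 54.9% in west, where the flask shows 54.5% as trapped intermediate. The neighbour of west with 80 mM substrate keeps the loading of west and has capture agent at 0.0250 equiv, the same concentration as west, so its reach stays 0.188. Its gas share falls to 0.113, below that reach, which gives a substrate floor of 88.7%. That neighbour ends with 90.6% substrate and 9.23% target. Its target over reach gives 49.1%, and its trapped intermediate stands at 47.7% of the catalyst charged.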